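# Synthesis plan for CNP0234428.1 (compound 20) through a bridge-directed conjugate addition–benzylation of isolevoglucosenone

Numbering used throughout: the ring of 20 is O1, C2, C3 (benzyl-bearing), C4 (carbinol-bearing), C5, and the carbinol carbon is C7. Sugar positions are written C-1 to C-6 (carbohydrate numbering).

## The problem

- Compound 20 is a trans-3,4-disubstituted tetrahydrofuran in which C2 and C5 are plain OCH2 groups. C3 carries a 4-hydroxy-3-methoxybenzyl group, and C4 carries the carbinol carbon C7 with the second guaiacyl ring.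
- The three contiguous stereocentres are C3 (R), C4 (R) and C7 (R). The trans relation of C3 and C4 can be relayed from one to the other, but its absolute sense needs an outside source, and C7 can only be controlled from C4 or by a reagent.
- For an aryl ketone at C7 on the finished ring, the Felkin–Anh model (hydride anti to the more substituted neighbour C3) and β-chelation to O1 both point to the 7S epimer. C7 therefore calls for reagent control.
- The C7 hydroxyl is a p-hydroxybenzylic alcohol. It ionises under acid, a free hydroxymethyl group would then capture it as a 2-aryltetrahydrofuran, and it is prone to hydrogenolysis once the para phenol is free. Both phenols must be masked through the organometallic step.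
- The feature that permits the key step is that C3 and C4 each bear exactly one exocyclic carbon: C7 at the oxidation level of an aryl ketone, and the benzylic CH2. This is the pattern left when an acyl-anion equivalent and a benzyl halide add across the β- and α-carbons of an enone. The carbonyl carbon and the carbon beyond the β-position then become the two OCH2 groups.
- A 1,6-anhydro sugar enone supplies this four-carbon unit with one face closed by the bridge. Levoglucosenone 1 itself, the (1S,5R) enantiomer, would be attacked at C-4 anti to the bridge and would give the (3S,4S) ring. The enone is therefore used in its carbonyl-transposed form 4, in which the β-carbon is C-2, next to the anomeric centre. Sugar C-1, C-2, C-3 and C-4 then become C5, C4, C3 and C2 of 20.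

## Retrosynthesis

**Protecting groups (20 ⇐ 19 ⇐ 18).** The last operations only unmask heteroatoms. The C7 silyl ether of 19 is removed last with buffered fluoride, and the two phenols are released from the benzyl ethers of 18 one step earlier. This order keeps the benzylic C7–O bond silylated during hydrogenolysis. No C–C or ring bond is involved.

**Ring C–O bond (18 ⇐ 17).** Cutting O1–C2 (or, equivalently, O1–C5) opens the ring to the 1,4-diol 17, which has two primary hydroxyls. Either one can be activated, since both modes close to the same ring. The silyl ether on C7 removes the only competing nucleophile, which would otherwise give a 2-aryltetrahydrofuran. This cut is preferred to a ring C–C cut because it postpones ring formation until all three stereocentres exist.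

**Both CH2OH groups from one masked precursor (17 ⇐ 16 ⇐ 15 ⇐ 14).**
- Diol 17 is traced to the bicyclic acylal lactone 16. Its lactone carbonyl (C-4) and acetal carbon (C-1) are both reduced by one hydride reagent, while C-5 and C-6 fall away as ethylene glycol.
- The C7 stereocentre is disconnected at this stage: 16 comes from alcohol 15, and 15 from aryl ketone 14 by catalyst-controlled reduction.
- The timing is forced. The ketone must be reduced before C-1 is unveiled as an aldehyde, because a β-keto aldehyde would erase the C4 centre. It must be reduced after the ring ketone has been consumed, because borane would otherwise reduce that ketone as well.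

**Oxygen insertion (14 ⇐ 13 ⇐ 12).** The acylal lactone 14 is the Baeyer–Villiger product of ring ketone 13, with oxygen inserted between C-4 and the α-oxygenated bridgehead C-5. This single oxidation prepares the excision of both superfluous sugar carbons. The peracid requires a sulfur-free substrate, so the dithiane of 12 is hydrolysed first to the diketone 13.

**Key disconnection (12 ⇐ 4 + 7 + 9).** Two exocyclic C–C bonds are cut at adjacent carbons: C4–C7 and C3–CH2Ar. The precursors are enone 4, the aryl dithiane 7 as acyl-anion equivalent, and the benzylic bromide 9. Compared with ring C–C or C–O cuts, this removes both aryl-bearing side chains at once and leaves a six-carbon chiral-pool enone. The forward reaction must give 1,4-addition anti to the bridge at C-2 and C-alkylation trans at C-3.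

**Carbonyl transposition (4 ⇐ 3 ⇐ 2 ⇐ 1).** Isolevoglucosenone 4 is reached from levoglucosenone 1 by the standard 1,3-transposition: epoxide 2, Wharton rearrangement to allylic alcohol 3, and oxidation. The three steps are the price of reading the bridge in the sense that 20 requires.

**Side-chain components (7 ⇐ 5 + 6; 9 ⇐ 8).** Dithiane 7 comes from O-benzylvanillin 5 and propane-1,3-dithiol 6, and bromide 9 from the benzylic alcohol 8.

## Roads not taken

**Alternative 1:** carbonyl ylide cycloaddition.
- Cut: C2–C3 and C4–C5, a [3+2] retron.
- Forward step: the parent carbonyl ylide, released by CsF from chloromethyl trimethylsilylmethyl ether A3, adds across the E-alkene of the N-aroylacryloyl camphorsultam A2. The product is the trans-3-aroyl-4-(sultam-carbonyl)tetrahydrofuran A1.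
- Merits: the ring and both ring stereocentres are made in one step, trans by alkene geometry. Ring construction is clearly shorter than in the chosen route, where six steps separate 12 from the tetrahydrofuran 18.
- Weak points:
  - A1 carries a carboxyl-level carbon where 20 has CH2Ar. The second aryl group must still be attached and that carbon fully deoxygenated while C7 stays at the carbinol level, a differentiation of two benzylic oxygenated carbons that costs several steps.
  - Facial control depends on an auxiliary acting on a small, short-lived, non-chelated dipole.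
  - C7 is still set by a ketone reduction with the same unfavourable substrate bias.
- Comparison: the chosen plan sets against the shorter ring synthesis that both side chains are complete after the key step and that the stereocontrol comes from a rigid bicycle.

**Alternative 2:** alkoxymethyl radical cyclisation.
- Cut: C2–C3.
- Forward step: Bu3SnH with AIBN converts the phenylselenomethyl ether A5 into an alkoxymethyl radical that closes 5-exo onto the styrene. The product A4 is the fully protected target and is identical with compound 18.
- Merits: the end game is as short as can be, and equal to steps 13 and 14 here. The conditions are neutral, and a chair-like transition state with the C4 substituent pseudo-equatorial favours the trans ring.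
- Weak points:
  - A5 must already contain C4 and C7 with the correct relative and absolute configuration, so the stereochemical problem is moved to an acyclic aldol or allylation.
  - The diastereoselectivity of closure for a singly substituted 3-oxahexenyl radical is usually moderate.
  - Tin and selenium are used in stoichiometric amounts.
- Comparison: after ring closure this road is better than the chosen one. The chosen plan offers in return template control for C3 and C4, and a C7 centre that is installed independently and can be corrected by re-oxidation.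

**Alternative 3:** oxetane desymmetrisation.
- Cut: O1–C5.
- Forward step: with the chiral catalyst (salen)Co(OTf), the allylic hydroxyl of the 2-(oxetan-3-yl)-3-arylprop-2-en-1-ol A7 opens one enantiotopic oxetane CH2. The product is the 4-benzylidene-tetrahydrofuran-3-ylmethanol A6.
- Merits: chirality comes from a catalyst and an achiral precursor, there is no degradation of a template, and the step count is probably somewhat lower than 14. A later aryl Grignard addition to the derived aldehyde would be Felkin-sensed for 7R, a real advantage over any ketone reduction.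
- Weak points:
  - A6 has only one of the three stereocentres. C3 must come from a hydroxyl-directed hydrogenation of the benzylidene group, and C7 from an addition to an α-epimerisable aldehyde.
  - The catalyst has not been shown with an alkenyl-substituted oxetane and an allylic alcohol nucleophile.
  - A6 can lose its stereocentre by alkene migration.
- Comparison: the chosen plan is longer but fixes two stereocentres in one template-controlled step and relies only on reactions with close precedent.

Key step: step 6

Remark: commercial levoglucosenone is taken to be the (1S,5R) enantiomer obtained from cellulose, and O-benzylvanillin 5 and its benzylic alcohol 8 are taken as catalogue chemicals (each is one step from vanillin).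

## Route

Step 1
Reactants: 1 levoglucosenone
Product: 2 levoglucosenone 3,4-epoxide (1,6:3,4-dianhydro-β-D-ribo-hexopyranos-2-ulose, oxirane anti to the 1,6-anhydro bridge)
Conditions: t-BuOOH (decane solution), DBU (0.2 equiv), THF, 0 °C
Reagents that add atoms: tert-butyl hydroperoxide, CC(C)(C)OO
Why: Weitz–Scheffer nucleophilic epoxidation; the peroxide anion adds to C-4 on the face opposite the bridge and the enolate closes the oxirane on that face. An alkyl hydroperoxide is used because H2O2 would trigger Baeyer–Villiger cleavage of this ketone; both new centres are erased again by step 3.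

Step 2
Reactants: 2 levoglucosenone 3,4-epoxide
Product: 3 1,6-anhydro-2,3-dideoxy-β-D-erythro-hex-2-enopyranose
Conditions: N2H4·H2O, AcOH (cat.), MeOH, 0 °C to rt
Reagents that add atoms: none
Why: Wharton transposition; hydrazone formation, oxirane opening and loss of N2 move the double bond to C-2/C-3 and leave the former oxirane oxygen as the C-4 hydroxyl, whose configuration is immaterial.

Step 3
Reactants: 3 1,6-anhydro-2,3-dideoxy-β-D-erythro-hex-2-enopyranose
Product: 4 isolevoglucosenone, (1R,5R)-6,8-dioxabicyclo[3.2.1]oct-3-en-2-one
Conditions: MnO2, CH2Cl2, rt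
Reagents that add atoms: none
Why: Allylic alcohol oxidation with MnO2 completes the 1,3-carbonyl transposition; the flanking bridgeheads cannot enolise, so the enone is configurationally safe.

Step 4
Reactants: 5 4-benzyloxy-3-methoxybenzaldehyde; 6 propane-1,3-dithiol
Product: 7 2-(4-benzyloxy-3-methoxyphenyl)-1,3-dithiane
Conditions: BF3·OEt2 (cat.), CH2Cl2, 0 °C to rt
Reagents that add atoms: none
Why: Lewis-acid-catalysed dithioacetalisation of an aromatic aldehyde (Corey–Seebach dithiane formation).

Step 5
Reactants: 8 (4-benzyloxy-3-methoxyphenyl)methanol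
Product: 9 4-benzyloxy-3-methoxybenzyl bromide
Conditions: PBr3, Et2O, 0 °C; used freshly
Reagents that add atoms: phosphorus tribromide, BrP(Br)Br
Why: Bromide displacement of the benzylic phosphite ester; the electron-rich bromide is labile and is therefore made just before use.

Step 6
Reactants: 7 2-(4-benzyloxy-3-methoxyphenyl)-1,3-dithiane; 4 isolevoglucosenone; 9 4-benzyloxy-3-methoxybenzyl bromide
Product: 12 (1R,3R,4R,5R)-3-(4-benzyloxy-3-methoxybenzyl)-4-[2-(4-benzyloxy-3-methoxyphenyl)-1,3-dithian-2-yl]-6,8-dioxabicyclo[3.2.1]octan-2-one, via lithiated dithiane 10 (not isolated), via lithium enolate 11 (not isolated)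
Conditions: 7, n-BuLi, THF, −78 °C; DMPU, then 4, −78 °C; then 9, −78 to −20 °C; aq. NH4Cl
Reagents that add atoms: none
Why: n-BuLi deprotonates 7 to the sulfur-stabilised benzylic anion 10, which as a DMPU-separated ion pair adds in Michael fashion to the β-carbon C-2 of 4 and not to the carbonyl. The anion approaches C-2 anti to the C-1–O-6 bond of the 1,6-anhydro bridge, the only open face of the bicycle, and this sets the centre that becomes C4 of 20. The enolate 11 is regiochemically fixed because the other α-carbon is a bridgehead, and it is C-benzylated by the soft bromide 9 on the face opposite the new quaternary dithianyl group, which sets the future C3 trans. No ring is closed; two C–C bonds (C4–C7 and C3–CH2Ar) and two stereocentres are formed. The closest known reaction type is the conjugate addition of 2-aryl-1,3-dithiane anions to cyclic enones and butenolides with in situ enolate alkylation by benzylic halides, together with bridge-controlled Michael additions to levoglucosenone-type enones. The step needs 1,4- over 1,2-addition (aryl-stabilised anion, DMPU), C- over O-alkylation (lithium enolate, benzylic bromide) and two facial selectivities (the bridge at C-2, the vicinal dithianyl group at C-3).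

Step 7
Reactants: 12 the dithianyl ketone
Product: 13 (1R,3R,4R,5R)-4-(4-benzyloxy-3-methoxybenzoyl)-3-(4-benzyloxy-3-methoxybenzyl)-6,8-dioxabicyclo[3.2.1]octan-2-one
Conditions: PhI(OCOCF3)2, MeCN–H2O (9:1), 0 °C, short reaction time
Reagents that add atoms: water, O
Why: Oxidative dithiane hydrolysis with a hypervalent iodine reagent; sulfur is activated, water captures the thionium ion and the aryl ketone is released. The medium is non-basic, which avoids enolisation of the 1,4-diketone and β-elimination of the acetal oxygens.

Step 8
Reactants: 13 the 1,4-diketone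
Product: 14 (1S,4R,5R,6R)-5-(4-benzyloxy-3-methoxybenzoyl)-4-(4-benzyloxy-3-methoxybenzyl)-2,7,9-trioxabicyclo[4.2.1]nonan-3-one
Conditions: mCPBA, NaHCO3, CH2Cl2, 0 °C to rt
Reagents that add atoms: 3-chloroperbenzoic acid, OOC(=O)c1cccc(Cl)c1
Why: Baeyer–Villiger oxidation; the strained α-alkoxy ring ketone should form the Criegee adduct far faster than the conjugated, electron-rich aryl ketone under buffered conditions. The α-oxygenated bridgehead C-5 migrates with retention in preference to the benzyl-bearing C-3, as in 7-oxanorbornanones and dihydrolevoglucosenone, giving the acylal lactone.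

Step 9
Reactants: 14 the keto acylal lactone
Product: 15 (1S,4R,5S,6R)-4-(4-benzyloxy-3-methoxybenzyl)-5-[(R)-(4-benzyloxy-3-methoxyphenyl)(hydroxy)methyl]-2,7,9-trioxabicyclo[4.2.1]nonan-3-one
Conditions: 1-methyl-3,3-diphenyltetrahydro-1H,3H-pyrrolo[1,2-c][1,3,2]oxazaborole (Me-CBS, 0.2–1.0 equiv, used as whichever enantiomer delivers the 7R alcohol), BH3·SMe2, THF, −20 °C; MeOH quench
Reagents that add atoms: none
Why: Corey–Bakshi–Shibata reduction; the ketone binds the catalyst boron anti to the aryl group, taken as the larger substituent as in acetophenone-type substrates, and the chosen catalyst enantiomer then delivers hydride to the face that gives the (R)-carbinol. Reagent control is chosen because the two ring neighbours of C-2 are sterically alike, and borane leaves the lactone untouched at this temperature.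

Step 10
Reactants: 15 the hydroxy acylal lactone
Product: 16 (1S,4R,5S,6R)-4-(4-benzyloxy-3-methoxybenzyl)-5-[(R)-(4-benzyloxy-3-methoxyphenyl)(tert-butyldimethylsilyloxy)methyl]-2,7,9-trioxabicyclo[4.2.1]nonan-3-one
Conditions: TBSOTf, 2,6-lutidine, CH2Cl2, −78 °C
Reagents that add atoms: tert-butyldimethylsilyl trifluoromethanesulfonate, CC(C)(C)[Si](C)(C)OS(=O)(=O)C(F)(F)F
Why: Silylation of the secondary benzylic alcohol is fast at −78 °C and should outrun translactonisation onto the acylal carbonyl. The silyl ether keeps the C7 oxygen out of the ring closure and later shields the benzylic C–O bond from hydrogenolysis.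

Step 11
Reactants: 16 the silylated acylal lactone
Product: 17 (2R,3R)-2-(4-benzyloxy-3-methoxybenzyl)-3-[(R)-(4-benzyloxy-3-methoxyphenyl)(tert-butyldimethylsilyloxy)methyl]butane-1,4-diol
Conditions: LiAlH4, THF, 0 °C to rt; aqueous potassium sodium tartrate work-up
Reagents that add atoms: none
Why: Hydride reduction of the lactone; the hemiacetals at C-5 and then at C-1 collapse in turn and each aldehyde is reduced as it appears, so C-4 and C-1 emerge as the two CH2OH groups and C-5/C-6 leave as ethylene glycol. The three stereocentres are untouched because the C-1 aldehyde is reduced faster than C-2 can epimerise.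

Step 12
Reactants: 17 the 1,4-diol
Product: 18 tert-butyl{(R)-(4-benzyloxy-3-methoxyphenyl)[(3R,4R)-4-(4-benzyloxy-3-methoxybenzyl)tetrahydrofuran-3-yl]methoxy}dimethylsilane
Conditions: PPh3, DIAD, THF, 0 °C to rt
Reagents that add atoms: none
Why: Mitsunobu cyclodehydration; one primary hydroxyl is activated as its oxyphosphonium ion and displaced by the other (5-exo-tet). Both activation modes give the same tetrahydrofuran and no stereocentre takes part.

Step 13
Reactants: 18 the protected tetrahydrofuran
Product: 19 4-{(R)-(tert-butyldimethylsilyloxy)[(3R,4R)-4-(4-hydroxy-3-methoxybenzyl)tetrahydrofuran-3-yl]methyl}-2-methoxyphenol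
Conditions: H2 (1 atm), 10% Pd/C, EtOAc, rt
Reagents that add atoms: none
Why: Hydrogenolysis of the two aryl benzyl ethers under neutral conditions; with C7 still silylated the p-hydroxybenzylic C–O bond has no quinone methide pathway for reductive loss.

Step 14
Reactants: 19 the silyl ether bisphenol
Product: 20 4-{(R)-hydroxy[(3R,4R)-4-(4-hydroxy-3-methoxybenzyl)tetrahydrofuran-3-yl]methyl}-2-methoxyphenol
Conditions: Bu4NF, AcOH (1:1), THF, rt
Reagents that add atoms: none
Why: Fluoride cleavage of the silyl ether; acetic acid buffering keeps the phenols protonated, so the p-hydroxybenzylic alcohol is not exposed to base or acid.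

## Compound list

1 | levoglucosenone, (1S,5R)-6,8-dioxabicyclo[3.2.1]oct-2-en-4-one | O=C1C=C[C@H]2CO[C@@H]1O2 | starting material
2 | levoglucosenone 3,4-epoxide, 1,6:3,4-dianhydro-β-D-ribo-hexopyranos-2-ulose (oxirane anti to the bridge) | O=C1[C@@H]3O[C@@H]3[C@H]2CO[C@@H]1O2 | intermediate
3 | 1,6-anhydro-2,3-dideoxy-β-D-erythro-hex-2-enopyranose (C-4 hydroxyl anti to the bridge) | O[C@H]1C=C[C@@H]2OC[C@H]1O2 | intermediate
4 | isolevoglucosenone, (1R,5R)-6,8-dioxabicyclo[3.2.1]oct-3-en-2-one | O=C1C=C[C@@H]2OC[C@H]1O2 | intermediate
5 | 4-benzyloxy-3-methoxybenzaldehyde | COc1cc(C=O)ccc1OCc1ccccc1 | starting material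
6 | propane-1,3-dithiol | SCCCS | starting material
7 | 2-(4-benzyloxy-3-methoxyphenyl)-1,3-dithiane | COc1cc(C2SCCCS2)ccc1OCc1ccccc1 | intermediate
8 | (4-benzyloxy-3-methoxyphenyl)methanol | COc1cc(CO)ccc1OCc1ccccc1 | starting material
9 | 4-benzyloxy-3-methoxybenzyl bromide | COc1cc(CBr)ccc1OCc1ccccc1 | intermediate
10 | 2-lithio-2-(4-benzyloxy-3-methoxyphenyl)-1,3-dithiane | [Li]C1(c2ccc(OCc3ccccc3)c(OC)c2)SCCCS1 | intermediate
11 | lithium enolate of the C-2 adduct, lithium 4-[2-(4-benzyloxy-3-methoxyphenyl)-1,3-dithian-2-yl]-6,8-dioxabicyclo[3.2.1]oct-2-en-2-olate (dithianyl group anti to the bridge) | [Li]OC1=C[C@@H](C2(c3ccc(OCc4ccccc4)c(OC)c3)SCCCS2)[C@@H]5OC[C@H]1O5 | intermediate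
12 | (1R,3R,4R,5R)-3-(4-benzyloxy-3-methoxybenzyl)-4-[2-(4-benzyloxy-3-methoxyphenyl)-1,3-dithian-2-yl]-6,8-dioxabicyclo[3.2.1]octan-2-one | O=C1[C@H](Cc2ccc(OCc3ccccc3)c(OC)c2)[C@@H](C4(c5ccc(OCc6ccccc6)c(OC)c5)SCCCS4)[C@@H]7OC[C@H]1O7 | intermediate
13 | (1R,3R,4R,5R)-4-(4-benzyloxy-3-methoxybenzoyl)-3-(4-benzyloxy-3-methoxybenzyl)-6,8-dioxabicyclo[3.2.1]octan-2-one | O=C1[C@H](Cc2ccc(OCc3ccccc3)c(OC)c2)[C@@H](C(=O)c5ccc(OCc6ccccc6)c(OC)c5)[C@@H]7OC[C@H]1O7 | intermediate
14 | (1S,4R,5R,6R)-5-(4-benzyloxy-3-methoxybenzoyl)-4-(4-benzyloxy-3-methoxybenzyl)-2,7,9-trioxabicyclo[4.2.1]nonan-3-one | O=C1[C@H](Cc2ccc(OCc3ccccc3)c(OC)c2)[C@@H](C(=O)c5ccc(OCc6ccccc6)c(OC)c5)[C@@H]7OC[C@H](O1)O7 | intermediate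
15 | (1S,4R,5S,6R)-4-(4-benzyloxy-3-methoxybenzyl)-5-[(R)-(4-benzyloxy-3-methoxyphenyl)(hydroxy)methyl]-2,7,9-trioxabicyclo[4.2.1]nonan-3-one | O=C1[C@H](Cc2ccc(OCc3ccccc3)c(OC)c2)[C@@H]([C@@H](O)c5ccc(OCc6ccccc6)c(OC)c5)[C@@H]7OC[C@H](O1)O7 | intermediate
16 | (1S,4R,5S,6R)-4-(4-benzyloxy-3-methoxybenzyl)-5-[(R)-(4-benzyloxy-3-methoxyphenyl)(tert-butyldimethylsilyloxy)methyl]-2,7,9-trioxabicyclo[4.2.1]nonan-3-one | O=C1[C@H](Cc2ccc(OCc3ccccc3)c(OC)c2)[C@@H]([C@@H](O[Si](C)(C)C(C)(C)C)c5ccc(OCc6ccccc6)c(OC)c5)[C@@H]7OC[C@H](O1)O7 | intermediate
17 | (2R,3R)-2-(4-benzyloxy-3-methoxybenzyl)-3-[(R)-(4-benzyloxy-3-methoxyphenyl)(tert-butyldimethylsilyloxy)methyl]butane-1,4-diol | OC[C@H](Cc1ccc(OCc2ccccc2)c(OC)c1)[C@H](CO)[C@@H](O[Si](C)(C)C(C)(C)C)c1ccc(OCc2ccccc2)c(OC)c1 | intermediate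
18 | tert-butyl{(R)-(4-benzyloxy-3-methoxyphenyl)[(3R,4R)-4-(4-benzyloxy-3-methoxybenzyl)tetrahydrofuran-3-yl]methoxy}dimethylsilane | COc1cc(C[C@H]2COC[C@@H]2[C@@H](O[Si](C)(C)C(C)(C)C)c2ccc(OCc3ccccc3)c(OC)c2)ccc1OCc1ccccc1 | intermediate
19 | 4-{(R)-(tert-butyldimethylsilyloxy)[(3R,4R)-4-(4-hydroxy-3-methoxybenzyl)tetrahydrofuran-3-yl]methyl}-2-methoxyphenol | COc1cc(C[C@H]2COC[C@@H]2[C@@H](O[Si](C)(C)C(C)(C)C)c2ccc(O)c(OC)c2)ccc1O | intermediate
20 | 4-{(R)-hydroxy[(3R,4R)-4-(4-hydroxy-3-methoxybenzyl)tetrahydrofuran-3-yl]methyl}-2-methoxyphenol | COc1cc(C[C@H]2COC[C@@H]2[C@@H](O)c2ccc(O)c(OC)c2)ccc1O | target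

## Step count and risks

Total: 14 steps. Longest linear sequence: 12 steps (steps 1–3 and 6–14).

**Step 6 (key step).**
- What may go wrong: sluggish C-benzylation of the hindered lithium enolate next to the quaternary dithianyl carbon, with proton transfer or reversal of the Michael addition on warming; and incomplete facial control in the benzylation, because the face anti to the dithianyl group is the one that looks toward the bridge.
- Fallback: enolate 11, generated as before from 4 and 7, is trapped with the far more reactive aldehyde 5. This gives the aldol adduct F1 (epimers at the new carbinol carbon), formed on the same face. Ionic deoxygenation of its electron-rich benzylic hydroxyl with Et3SiH and CF3CO2H, which the dithiane tolerates, returns to 12.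

**Step 8.**
- What may go wrong: competing peracid attack at the aroyl ketone (aryl migration) or at the electron-rich rings; enolisation and β-elimination of the sensitive 1,4-diketone; hydrolytic loss of the acylal during isolation.
- Fallback: the sequence sets out from 12 and keeps the dithiane as the ketone protecting group.
  - NaBH4 reduces the ring ketone to the C-4 alcohol F2; either epimer serves.
  - Aqueous acid, to which dithiane and benzyl ethers are stable, opens the 1,6-anhydro acetal, and NaBH4 reduces the freed hemiacetal to the tetraol F3.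
  - Brief NaIO4 cleavage of the C-4/C-5/C-6 triol gives an aldehyde that the C-1 hydroxyl captures as the lactol F4.
  - Et3SiH with BF3·OEt2 reduces the lactol to the tetrahydrofuran F5.
  - PhI(OCOCF3)2 releases the ketone F6, and reduction with Me-CBS of the required handedness gives the alcohol F7.
  - Silylation with TBSOTf returns to 18.

**Step 9.**
- What may go wrong: weak catalyst control. The alkyl side of the ketone is a doubly branched ring carbon and may compete with the aryl group for the role of the large substituent, and any substrate bias is of unknown sense.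
- Fallback: 14 is reduced without a chiral catalyst (NaBH4, CeCl3, MeOH, −40 °C) and the C7 epimers are separated by chromatography. The 7R fraction is 15. The 7S epimer F8 is returned to 14 by MnO2 oxidation of its benzylic alcohol and recycled.

**Step 11.**
- What may go wrong: incomplete collapse of the hemiacetal aluminates, so that aldehydes appear only on work-up; the C-1 aldehyde could then epimerise C-2 or remain as lactols.
- Fallback: the cascade is split. Treating 16 with K2CO3 in MeOH releases the ester aldehyde, and NaBH4 added to the same flask reduces it, so that the product closes to the γ-butyrolactone F9. At this stage the benzyl-bearing centre can also be equilibrated to trans with DBU if needed. LiAlH4 reduction of F9 returns to 17.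

## Further compounds

F1 | step 6 | aldol adduct, 3-[(4-benzyloxy-3-methoxyphenyl)(hydroxy)methyl]-4-[2-(4-benzyloxy-3-methoxyphenyl)-1,3-dithian-2-yl]-6,8-dioxabicyclo[3.2.1]octan-2-one (ring centres as in 12, carbinol epimers) | O=C1[C@H](C(O)c2ccc(OCc3ccccc3)c(OC)c2)[C@@H](C4(c5ccc(OCc6ccccc6)c(OC)c5)SCCCS4)[C@@H]7OC[C@H]1O7
F2 | step 8 | C-4 alcohol of 12, 3-(4-benzyloxy-3-methoxybenzyl)-4-[2-(4-benzyloxy-3-methoxyphenyl)-1,3-dithian-2-yl]-6,8-dioxabicyclo[3.2.1]octan-2-ol (carbinol epimers) | OC1[C@H](Cc2ccc(OCc3ccccc3)c(OC)c2)[C@@H](C4(c5ccc(OCc6ccccc6)c(OC)c5)SCCCS4)[C@@H]7OC[C@H]1O7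
F3 | step 8 | tetraol, 3-(4-benzyloxy-3-methoxybenzyl)-2-[2-(4-benzyloxy-3-methoxyphenyl)-1,3-dithian-2-yl]-2,3-dideoxyhexitol (C-4 epimers, C-5 as in the D-sugar) | OC[C@H](C1(c2ccc(OCc3ccccc3)c(OC)c2)SCCCS1)[C@@H](Cc1ccc(OCc2ccccc2)c(OC)c1)C(O)[C@H](O)CO
F4 | step 8 | lactol, (3R,4R)-3-(4-benzyloxy-3-methoxybenzyl)-4-[2-(4-benzyloxy-3-methoxyphenyl)-1,3-dithian-2-yl]tetrahydrofuran-2-ol (anomers) | OC1OC[C@H](C2(c3ccc(OCc4ccccc4)c(OC)c3)SCCCS2)[C@H]1Cc1ccc(OCc2ccccc2)c(OC)c1
F5 | step 8 | 2-(4-benzyloxy-3-methoxyphenyl)-2-[trans-4-(4-benzyloxy-3-methoxybenzyl)tetrahydrofuran-3-yl]-1,3-dithiane | C1OC[C@H](C2(c3ccc(OCc4ccccc4)c(OC)c3)SCCCS2)[C@H]1Cc1ccc(OCc2ccccc2)c(OC)c1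
F6 | step 8 | (4-benzyloxy-3-methoxyphenyl)[trans-4-(4-benzyloxy-3-methoxybenzyl)tetrahydrofuran-3-yl]methanone | C1OC[C@H](C(=O)c2ccc(OCc3ccccc3)c(OC)c2)[C@H]1Cc1ccc(OCc2ccccc2)c(OC)c1
F7 | step 8 | (R)-(4-benzyloxy-3-methoxyphenyl)[(3R,4R)-4-(4-benzyloxy-3-methoxybenzyl)tetrahydrofuran-3-yl]methanol | C1OC[C@H]([C@@H](O)c2ccc(OCc3ccccc3)c(OC)c2)[C@H]1Cc1ccc(OCc2ccccc2)c(OC)c1
F8 | step 9 | C7 epimer of 15, with the (S)-configured carbinol | O=C1[C@H](Cc2ccc(OCc3ccccc3)c(OC)c2)[C@@H]([C@H](O)c5ccc(OCc6ccccc6)c(OC)c5)[C@@H]7OC[C@H](O1)O7
F9 | step 11 | (3R,4R)-3-(4-benzyloxy-3-methoxybenzyl)-4-[(R)-(4-benzyloxy-3-methoxyphenyl)(tert-butyldimethylsilyloxy)methyl]dihydrofuran-2(3H)-one | O=C1OC[C@H]([C@@H](O[Si](C)(C)C(C)(C)C)c2ccc(OCc3ccccc3)c(OC)c2)[C@H]1Cc1ccc(OCc2ccccc2)c(OC)c1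
A1 | alternative 1 | N-{[trans-4-(4-benzyloxy-3-methoxybenzoyl)tetrahydrofuran-3-yl]carbonyl}bornane-10,2-sultam | COc1cc(C(=O)[C@H]2COC[C@@H]2C(=O)N3S(=O)(=O)C[C@@]45CC[C@@H](C[C@H]34)C5(C)C)ccc1OCc1ccccc1
A2 | alternative 1 | N-[(E)-4-(4-benzyloxy-3-methoxyphenyl)-4-oxobut-2-enoyl]bornane-10,2-sultam | COc1cc(C(=O)/C=C/C(=O)N2S(=O)(=O)C[C@@]34CC[C@@H](C[C@H]23)C4(C)C)ccc1OCc1ccccc1
A3 | alternative 1 | chloromethyl trimethylsilylmethyl ether | C[Si](C)(C)COCCl
A4 | alternative 2 | fully protected target, identical with 18 | COc1cc(C[C@H]2COC[C@@H]2[C@@H](O[Si](C)(C)C(C)(C)C)c2ccc(OCc3ccccc3)c(OC)c2)ccc1OCc1ccccc1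
A5 | alternative 2 | phenylselenomethyl ether of the (E)-styrenyl homoallylic alcohol, with the C4 and C7 centres of 20 | COc1cc(/C=C/[C@H](COC[Se]c2ccccc2)[C@@H](O[Si](C)(C)C(C)(C)C)c2ccc(OCc3ccccc3)c(OC)c2)ccc1OCc1ccccc1
A6 | alternative 3 | [(E)-4-(4-benzyloxy-3-methoxybenzylidene)tetrahydrofuran-3-yl]methanol | OC[C@H]1COC/C1=C/c1ccc(OCc2ccccc2)c(OC)c1
A7 | alternative 3 | (E)-3-(4-benzyloxy-3-methoxyphenyl)-2-(oxetan-3-yl)prop-2-en-1-ol | OC/C(C1COC1)=C/c1ccc(OCc2ccccc2)c(OC)c1
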